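Jezonodione is a bicyclo[3.2.1]oct-3-ene-2,8-dione. The route exploits that its two-carbon bridge C6–C7 (both aryl-bearing CH) is the former C=C of an (E)-stilbene, attached to C5 and C1, the two carbons flanking the C8 ketone of an oxygenated six-membered ring (C1–C5, C8). Both bonds, C5–C6 and C1–C7, are made at once: a 2-methoxy-6-styryl-1,4-benzoquinone held on a chiral titanium TADDOLate adds persilylated piceatannol in an enantioselective cationic [5+2] cycloaddition that closes the cyclopentanone ring (C1, C8, C5, C6, C7) and sets all four stereocentres. The surplus C3 enol oxygen is then removed through its triflate, and the six silyl ethers last.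

Key step: step 6

Assumption: the (4R,5R)-TADDOLate is taken to shield the quinone face that leads to the (1R,5R,6R,7R) adduct 10; should the opposite sense be found, the equally available (4S,5S)-TADDOL is used in the same way. TBS = tert-butyldimethylsilyl; TADDOL = 2,2-dimethyl-α,α,α′,α′-tetraphenyl-1,3-dioxolane-4,5-dimethanol.

Step 1
Reactants: 1 piceatannol, (E)-3,3′,4,5′-tetrahydroxystilbene
Product: 2 (E)-3,3′,4,5′-tetrakis(TBS-oxy)stilbene
Conditions: TBSCl, imidazole, DMF, rt
Reagents that add atoms: tert-butyldimethylsilyl chloride, CC(C)(C)[Si](C)(C)Cl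
Why: Standard phenol silylation; the silyl ethers keep the catechol ring a para-oxygen donor for the key step and can later be removed without base.

Step 2
Reactants: 3 3,4-dihydroxybenzaldehyde
Product: 4 3,4-bis(TBS-oxy)benzaldehyde
Conditions: TBSCl, imidazole, DMF, rt
Reagents that add atoms: tert-butyldimethylsilyl chloride, CC(C)(C)[Si](C)(C)Cl
Why: Standard phenol silylation of both catechol hydroxyls.

Step 3
Reactants: 4 3,4-bis(TBS-oxy)benzaldehyde
Product: 5 3,4-bis(TBS-oxy)styrene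
Conditions: Ph3PCH3Br, KOtBu, THF, 0 °C to rt
Reagents that add atoms: methyltriphenylphosphonium bromide, C[P+](c1ccccc1)(c1ccccc1)c1ccccc1.[Br-]
Why: Wittig methylenation of an aromatic aldehyde, which aryl silyl ethers tolerate.

Step 4
Reactants: 5 3,4-bis(TBS-oxy)styrene; 6 2-bromo-6-methoxyphenol
Product: 7 2-{(E)-2-[3,4-bis(TBS-oxy)phenyl]ethenyl}-6-methoxyphenol
Conditions: Pd(OAc)2, P(o-tol)3, Et3N, MeCN, 85 °C
Reagents that add atoms: none
Why: Heck reaction of the aryl bromide at the terminal styrene carbon; syn insertion and syn β-hydride elimination should give the E-stilbene.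

Step 5
Reactants: 7 2-{(E)-2-[3,4-bis(TBS-oxy)phenyl]ethenyl}-6-methoxyphenol
Product: 8 2-{(E)-2-[3,4-bis(TBS-oxy)phenyl]ethenyl}-6-methoxy-1,4-benzoquinone
Conditions: (KSO3)2NO (Fremy's salt), KH2PO4 buffer, Bu4NHSO4 (cat.), CH2Cl2/H2O, rt
Reagents that add atoms: potassium nitrosodisulfonate, [K+].[K+].[O]N(S(=O)(=O)[O-])S(=O)(=O)[O-]
Why: Teuber oxidation; both ortho positions of the only free phenol are blocked and the para position is free, so the para-quinone should form.

Step 6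
Reactants: 8 2-{(E)-2-[3,4-bis(TBS-oxy)phenyl]ethenyl}-6-methoxy-1,4-benzoquinone; 2 (E)-3,3′,4,5′-tetrakis(TBS-oxy)stilbene
Product: 10 (1R,5R,6R,7R)-7-[3,4-bis(TBS-oxy)phenyl]-6-[3,5-bis(TBS-oxy)phenyl]-4-{(E)-2-[3,4-bis(TBS-oxy)phenyl]ethenyl}-3-hydroxybicyclo[3.2.1]oct-3-ene-2,8-dione (7-aryl syn to the C2–C4 enone bridge; 6-aryl syn to the C8 carbonyl), via O-methyl oxocarbenium titanate 9 (not isolated)
Conditions: (4R,5R)-TADDOL, TiCl4, Ti(OiPr)4 (excess chiral titanium TADDOLate), 4 Å MS, CH2Cl2, −78 °C; then aq. NaHCO3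
Reagents that add atoms: none
Why: Chelation of the tetravalent titanium TADDOLate by the C1 carbonyl and the 2-methoxy oxygen of 8 makes the quinone a 2-oxy-pentadienyl cation equivalent, electrophilic at quinone C5 and then nucleophilic at the enol-ether carbon C3; the stilbene adds across C5 and C3 in an asynchronous, endo-selective cationic [5+2] cycloaddition to give oxocarbenium titanate 9, which loses its O-methyl group to chloride and is hydrolysed to 10 (quinone C3, C4, C5, C6, C1, C2 become C1, C8, C5, C4, C3, C2). The closest known reaction type is the titanium-promoted [5+2] cycloaddition of 2-alkoxy-1,4-benzoquinones with styrenes to 7-aryl-3-hydroxybicyclo[3.2.1]oct-3-ene-2,8-diones, including its TADDOLate-mediated enantioselective form. The only ring closed is the cyclopentanone (C1, C8, C5, C6, C7), by two C–C bonds across the existing six-membered ring; in stepwise terms the second bond is a 5-(enolexo)-exo-trig capture of benzylic positive charge by the enol-ether carbon. Regiochemistry follows from charge stabilisation: the stilbene carbon bearing the 3,5-disilyloxyphenyl ring bonds first to quinone C5, because positive charge then develops next to the para-silyloxyphenyl ring, and this carbon closes onto quinone C3. The E geometry of 2 gives the trans C6/C7 relationship, the cation-stabilising catechol ring lies over the titanium-bound dienyl unit (endo) and so ends syn to the enone bridge, the bridgeheads follow from suprafacial addition to one quinone face, and the C2-symmetric TADDOLate chooses that face and thereby the absolute configuration of all four centres. The step needs carbon rather than oxygen closure (the dihydrobenzofuran pathway) and no later ionisation of the C1–C7 bond, which the low temperature, the chelated titanium enolate and a cold basic quench should secure.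

Step 7
Reactants: 10 (1R,5R,6R,7R)-3-hydroxy adduct
Product: 11 (1R,5R,6R,7R)-7-[3,4-bis(TBS-oxy)phenyl]-6-[3,5-bis(TBS-oxy)phenyl]-4-{(E)-2-[3,4-bis(TBS-oxy)phenyl]ethenyl}-2,8-dioxobicyclo[3.2.1]oct-3-en-3-yl trifluoromethanesulfonate
Conditions: Tf2O, 2,6-lutidine, CH2Cl2, −78 °C
Reagents that add atoms: trifluoromethanesulfonic anhydride, O=S(=O)(OS(=O)(=O)C(F)(F)F)C(F)(F)F
Why: O-sulfonylation of the acidic diosphenol hydroxyl, the only free OH, gives the enol triflate without touching the non-enolisable bridgehead positions.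

Step 8
Reactants: 11 enol triflate
Product: 12 (1S,5R,6R,7R)-7-[3,4-bis(TBS-oxy)phenyl]-6-[3,5-bis(TBS-oxy)phenyl]-4-{(E)-2-[3,4-bis(TBS-oxy)phenyl]ethenyl}bicyclo[3.2.1]oct-3-ene-2,8-dione (same spatial arrangement as 10; the C1 descriptor changes only through priority)
Conditions: Pd(OAc)2 (cat.), PPh3, HCO2H, Et3N, DMF, 50 °C
Reagents that add atoms: none
Why: Palladium-catalysed formate reduction of an enol triflate: oxidative addition of zerovalent palladium, formate exchange, decarboxylation and C–H reductive elimination should replace OTf by H with the alkene position and all stereocentres unchanged.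

Step 9
Reactants: 12 hexakis-TBS jezonodione
Product: 13 jezonodione, (1S,5R,6R,7R)-7-(3,4-dihydroxyphenyl)-6-(3,5-dihydroxyphenyl)-4-[(E)-2-(3,4-dihydroxyphenyl)ethenyl]bicyclo[3.2.1]oct-3-ene-2,8-dione
Conditions: HF·pyridine, pyridine, THF, 0 °C to rt
Reagents that add atoms: none
Why: Fluoride cleaves the six aryl O–Si bonds (silyl ether cleavage), and the buffered non-basic medium keeps the freed para-phenol protonated so that the C1–C7 bond should not break by retro-1,6-fragmentation.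

Compound list
1 | piceatannol | Oc1ccc(/C=C/c2cc(O)cc(O)c2)cc1O | starting material
2 | (E)-3,3′,4,5′-tetrakis(TBS-oxy)stilbene | CC(C)(C)[Si](C)(C)Oc1ccc(/C=C/c2cc(O[Si](C)(C)C(C)(C)C)cc(O[Si](C)(C)C(C)(C)C)c2)cc1O[Si](C)(C)C(C)(C)C | intermediate
3 | 3,4-dihydroxybenzaldehyde | O=Cc1ccc(O)c(O)c1 | starting material
4 | 3,4-bis(TBS-oxy)benzaldehyde | O=Cc1ccc(O[Si](C)(C)C(C)(C)C)c(O[Si](C)(C)C(C)(C)C)c1 | intermediate
5 | 3,4-bis(TBS-oxy)styrene | C=Cc1ccc(O[Si](C)(C)C(C)(C)C)c(O[Si](C)(C)C(C)(C)C)c1 | intermediate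
6 | 2-bromo-6-methoxyphenol | COc1cccc(Br)c1O | starting material
7 | 2-{(E)-2-[3,4-bis(TBS-oxy)phenyl]ethenyl}-6-methoxyphenol | COc1cccc(/C=C/c2ccc(O[Si](C)(C)C(C)(C)C)c(O[Si](C)(C)C(C)(C)C)c2)c1O | intermediate
8 | 2-{(E)-2-[3,4-bis(TBS-oxy)phenyl]ethenyl}-6-methoxy-1,4-benzoquinone | COC1=CC(=O)C=C(/C=C/c2ccc(O[Si](C)(C)C(C)(C)C)c(O[Si](C)(C)C(C)(C)C)c2)C1=O | intermediate
9 | (1R,5R,6R,7R) O-methyl oxocarbenium at C2 of the [5+2] adduct, its C3 enolate oxygen bound to dichloro[(4R,5R)-TADDOLato]titanate (zwitterion) | C[O+]=C1C(O[Ti-]%10(Cl)(Cl)OC(c3ccccc3)(c3ccccc3)[C@@H]3OC(C)(C)O[C@H]3C(c3ccccc3)(c3ccccc3)O%10)=C(/C=C/c2ccc(O[Si](C)(C)C(C)(C)C)c(O[Si](C)(C)C(C)(C)C)c2)[C@@H]2C(=O)[C@H]1[C@H](c1ccc(O[Si](C)(C)C(C)(C)C)c(O[Si](C)(C)C(C)(C)C)c1)[C@H]2c1cc(O[Si](C)(C)C(C)(C)C)cc(O[Si](C)(C)C(C)(C)C)c1 | intermediate (not isolated)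
10 | (1R,5R,6R,7R)-7-[3,4-bis(TBS-oxy)phenyl]-6-[3,5-bis(TBS-oxy)phenyl]-4-{(E)-2-[3,4-bis(TBS-oxy)phenyl]ethenyl}-3-hydroxybicyclo[3.2.1]oct-3-ene-2,8-dione | O=C1C(O)=C(/C=C/c2ccc(O[Si](C)(C)C(C)(C)C)c(O[Si](C)(C)C(C)(C)C)c2)[C@@H]2C(=O)[C@H]1[C@H](c1ccc(O[Si](C)(C)C(C)(C)C)c(O[Si](C)(C)C(C)(C)C)c1)[C@H]2c1cc(O[Si](C)(C)C(C)(C)C)cc(O[Si](C)(C)C(C)(C)C)c1 | intermediate
11 | (1R,5R,6R,7R)-7-[3,4-bis(TBS-oxy)phenyl]-6-[3,5-bis(TBS-oxy)phenyl]-4-{(E)-2-[3,4-bis(TBS-oxy)phenyl]ethenyl}-2,8-dioxobicyclo[3.2.1]oct-3-en-3-yl trifluoromethanesulfonate | O=C1C(OS(=O)(=O)C(F)(F)F)=C(/C=C/c2ccc(O[Si](C)(C)C(C)(C)C)c(O[Si](C)(C)C(C)(C)C)c2)[C@@H]2C(=O)[C@H]1[C@H](c1ccc(O[Si](C)(C)C(C)(C)C)c(O[Si](C)(C)C(C)(C)C)c1)[C@H]2c1cc(O[Si](C)(C)C(C)(C)C)cc(O[Si](C)(C)C(C)(C)C)c1 | intermediate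
12 | (1S,5R,6R,7R)-7-[3,4-bis(TBS-oxy)phenyl]-6-[3,5-bis(TBS-oxy)phenyl]-4-{(E)-2-[3,4-bis(TBS-oxy)phenyl]ethenyl}bicyclo[3.2.1]oct-3-ene-2,8-dione | O=C1C=C(/C=C/c2ccc(O[Si](C)(C)C(C)(C)C)c(O[Si](C)(C)C(C)(C)C)c2)[C@@H]2C(=O)[C@H]1[C@H](c1ccc(O[Si](C)(C)C(C)(C)C)c(O[Si](C)(C)C(C)(C)C)c1)[C@H]2c1cc(O[Si](C)(C)C(C)(C)C)cc(O[Si](C)(C)C(C)(C)C)c1 | intermediate
13 | jezonodione, (1S,5R,6R,7R)-7-(3,4-dihydroxyphenyl)-6-(3,5-dihydroxyphenyl)-4-[(E)-2-(3,4-dihydroxyphenyl)ethenyl]bicyclo[3.2.1]oct-3-ene-2,8-dione | O=C1C=C(/C=C/c2ccc(O)c(O)c2)[C@@H]2C(=O)[C@H]1[C@H](c1ccc(O)c(O)c1)[C@H]2c1cc(O)cc(O)c1 | target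

Total step count: 9. Longest linear sequence: 8 steps (steps 2 to 9, from 3 to 13); step 1 is a one-step side branch.

Steps most likely to fail

Step 6. The hindered, only moderately nucleophilic stilbene may add too slowly to a quinone whose C5 is deactivated by the donor styryl arm. The benzylic positive charge may also be captured by the C4 oxygen or the adduct may re-ionise (dihydrobenzofuran formation), and face selection by the TADDOLate may be incomplete. Fallback, setting out from 6 and returning at 10: Teuber oxidation of 6 with (KSO3)2NO should give 2-bromo-6-methoxy-1,4-benzoquinone F1, a smaller and more electrophilic quinone without the competing alkene. F1 and 2 under the same titanium TADDOLate conditions should give (1R,5S,6R,7R)-4-bromo-7-[3,4-bis(TBS-oxy)phenyl]-6-[3,5-bis(TBS-oxy)phenyl]-3-hydroxybicyclo[3.2.1]oct-3-ene-2,8-dione F2. Separately, cross-metathesis of 5 with vinylboronic acid pinacol ester (second-generation Hoveyda–Grubbs catalyst, CH2Cl2, 40 °C) should give (E)-2-[3,4-bis(TBS-oxy)phenyl]ethenylboronic acid pinacol ester F3. Suzuki–Miyaura coupling of F2 with F3 (Pd(dppf)Cl2, K3PO4, THF/H2O, 50 °C) then installs the styryl arm at C4 after the cycloaddition and returns 10.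

Step 9. Once the para-hydroxyl of the C7 catechol is free, any phenoxide formed could push out the C1–C7 bond (retro-1,6-addition), driven by aromatisation of the six-membered ring, and the fragments could reclose through oxygen. Fallback, setting out from 12 and returning at 13: desilylation in the presence of an acylating agent (CsF, Ac2O, DMF, 0 °C) traps each phenoxide as it is released and should give the stable, purifiable hexaacetate of jezonodione F4. Neutral deacetylation (NH4OAc, MeOH/H2O, rt) then liberates 13 without strong base or fluoride.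

Step 5. The phenoxyl radical of 7 is delocalised into the electron-rich styryl arm and may couple through carbon or over-oxidise instead of being trapped at the para position. Fallback, setting out from 5 and returning at 8: the para oxygen is brought in from the start. Dakin oxidation (H2O2, NaOH) of commercial 5-bromovanillin should give 2-bromo-6-methoxybenzene-1,4-diol F5. Heck coupling of F5 with 5 (Pd(OAc)2, P(o-tol)3, Et3N, MeCN, 85 °C) should give 2-{(E)-2-[3,4-bis(TBS-oxy)phenyl]ethenyl}-6-methoxybenzene-1,4-diol F6. A two-electron oxidation of the hydroquinone (Ag2O, MgSO4, Et2O, rt) then gives 8 without free phenoxyl radicals.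

Further compounds
F1 | step 6 | 2-bromo-6-methoxy-1,4-benzoquinone | COC1=CC(=O)C=C(Br)C1=O
F2 | step 6 | (1R,5S,6R,7R)-4-bromo-7-[3,4-bis(TBS-oxy)phenyl]-6-[3,5-bis(TBS-oxy)phenyl]-3-hydroxybicyclo[3.2.1]oct-3-ene-2,8-dione | O=C1C(O)=C(Br)[C@@H]2C(=O)[C@H]1[C@H](c1ccc(O[Si](C)(C)C(C)(C)C)c(O[Si](C)(C)C(C)(C)C)c1)[C@H]2c1cc(O[Si](C)(C)C(C)(C)C)cc(O[Si](C)(C)C(C)(C)C)c1
F3 | step 6 | (E)-2-[3,4-bis(TBS-oxy)phenyl]ethenylboronic acid pinacol ester | CC1(C)OB(/C=C/c2ccc(O[Si](C)(C)C(C)(C)C)c(O[Si](C)(C)C(C)(C)C)c2)OC1(C)C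
F4 | step 9 | jezonodione hexaacetate, (1S,5R,6R,7R) | O=C1C=C(/C=C/c2ccc(OC(C)=O)c(OC(C)=O)c2)[C@@H]2C(=O)[C@H]1[C@H](c1ccc(OC(C)=O)c(OC(C)=O)c1)[C@H]2c1cc(OC(C)=O)cc(OC(C)=O)c1
F5 | step 5 | 2-bromo-6-methoxybenzene-1,4-diol | COc1cc(O)cc(Br)c1O
F6 | step 5 | 2-{(E)-2-[3,4-bis(TBS-oxy)phenyl]ethenyl}-6-methoxybenzene-1,4-diol | COc1cc(O)cc(/C=C/c2ccc(O[Si](C)(C)C(C)(C)C)c(O[Si](C)(C)C(C)(C)C)c2)c1O
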